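**Retrosynthetic overview**

1. The strategy rests on the pyrrole ring (ring B) of the indole. C3 carries CH2NMe2 and the neighbouring C2 carries bromine, so the C2=C3 unit maps onto a propargylamine alkyne whose second terminus holds a silyl group as a stand-in for the C2 bromine.
2. Last disconnection: C2–Br back to C2–SiMe3 (ipso-bromodesilylation of the 2-silylgramine).
3. Key disconnection: N1–C2 and C3–C3a, giving 4,5-dibromo-2-iodo-N-methylaniline and N,N-dimethyl-3-(trimethylsilyl)prop-2-yn-1-amine (Larock heteroannulation). Ring B is the only ring formed; the benzene ring (ring A) arrives with both bromines in place.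
4. The aniline comes from 3,4-dibromoaniline (ortho-iodination, N-formylation, borane reduction); the alkyne comes from N,N-dimethylprop-2-yn-1-amine (lithiation, silylation).

Key step: step 5

Remark: the target is achiral, so no stereocentre has to be set and all SMILES carry no stereodescriptors.

**Route**

Step 1
Reactants: 1 3,4-dibromoaniline
Product: 2 4,5-dibromo-2-iodoaniline
Conditions: NIS (1.05 equiv), AcOH, rt, dark
Reagents that add atoms: N-iodosuccinimide, O=C1CCC(=O)N1I
Why: Electrophilic aromatic iodination directed by the amino group; the para position is blocked by bromine and the ortho position not flanked by bromine is the more accessible one, so one equivalent of NIS should give the 2-iodo-4,5-dibromo isomer.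

Step 2
Reactants: 2 4,5-dibromo-2-iodoaniline
Product: 3 N-(4,5-dibromo-2-iodophenyl)formamide
Conditions: HCO2H, Ac2O (premixed, 55 °C, 2 h); then 2, THF, 0 °C to rt
Reagents that add atoms: formic acid, O=CO (delivered as acetic formic anhydride, CC(=O)OC=O, made in the flask from formic acid and acetic anhydride, CC(=O)OC(C)=O)
Why: N-Formylation by a mixed anhydride, whose formyl carbonyl is the more electrophilic and less hindered site, so this weakly nucleophilic ortho-iodoaniline should be acylated once and only at nitrogen.

Step 3
Reactants: 3 N-(4,5-dibromo-2-iodophenyl)formamide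
Product: 4 4,5-dibromo-2-iodo-N-methylaniline
Conditions: BH3·SMe2 (3 equiv), THF, 0 °C to 60 °C; MeOH, then aq. HCl, then aq. NaOH
Reagents that add atoms: none
Why: Borane reduction of a secondary formamide to the N-methylamine installs exactly one methyl group and should leave the C–I and C–Br bonds untouched, which LiAlH4 would not guarantee.

Step 4
Reactants: 5 N,N-dimethylprop-2-yn-1-amine; 6 chlorotrimethylsilane
Product: 8 N,N-dimethyl-3-(trimethylsilyl)prop-2-yn-1-amine, via lithium 3-(dimethylamino)prop-1-yn-1-ide 7 (not isolated)
Conditions: n-BuLi (1.05 equiv), THF, −78 °C; then Me3SiCl (1.1 equiv), −78 °C to rt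
Reagents that add atoms: chlorotrimethylsilane (compound 6), C[Si](C)(C)Cl
Why: Deprotonation of the terminal alkyne by n-BuLi and C-silylation of the lithium acetylide is a standard acetylide silylation in which the tertiary amine is a spectator.

Step 5
Reactants: 4 4,5-dibromo-2-iodo-N-methylaniline; 8 N,N-dimethyl-3-(trimethylsilyl)prop-2-yn-1-amine (2 equiv)
Product: 9 5,6-dibromo-1-methyl-2-(trimethylsilyl)gramine, that is 1-[5,6-dibromo-1-methyl-2-(trimethylsilyl)-1H-indol-3-yl]-N,N-dimethylmethanamine
Conditions: Pd(OAc)2 (5 mol %), LiCl (1 equiv), Na2CO3 (3 equiv), degassed dry DMF, 85–90 °C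
Reagents that add atoms: none
Why: This is a Larock heteroannulation: zerovalent palladium formed in situ from Pd(OAc)2 inserts into the C–I bond of 4, and alkyne 8 undergoes syn carbopalladation so that the aryl carbon (future C3a) bonds to the CH2NMe2-bearing alkyne carbon (future C3) while palladium sits on the silicon-bearing carbon (future C2). The N-methylamino group then displaces halide on the vinyl–divalent palladium species with loss of HX to Na2CO3, giving a six-membered azapalladacycle, and C–N reductive elimination forms N1–C2 and returns zerovalent palladium. Ring B is thus closed by reductive elimination from the palladacycle, a formal [3+2] annulation of the C–C–N unit of 4 onto the two alkyne carbons, and no stereocentre is formed. Regioselectivity is needed and is secured by the trimethylsilyl group, which as the bulkier alkyne substituent is placed next to palladium and therefore ends at C2. Chemoselectivity for C–I over the two C–Br bonds is needed and rests on the much faster oxidative addition of the aryl iodide to ligand-free, chloride-ligated palladium at this temperature, supported by stopping the reaction once 4 is consumed. The mild carbonate base in dry DMF is chosen so that the alkynyl and indolyl C–Si bonds should survive.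

Step 6
Reactants: 9 5,6-dibromo-1-methyl-2-(trimethylsilyl)gramine
Product: 12 2,5,6-tribromo-1-methylgramine, via silylgramine methanesulfonate salt 10 (not isolated), via target methanesulfonate salt 11 (not isolated)
Conditions: MsOH (1.0 equiv), MeCN, 0 °C; then NBS (1.05 equiv), 0 °C, dark; aq. NaOH/Na2S2O3 work-up
Reagents that add atoms: N-bromosuccinimide, O=C1CCC(=O)N1Br
Why: Electrophilic ipso-bromodesilylation of a 2-indolylsilane, in which bromine attacks the silicon-bearing C2, the cation at C3 is stabilised by the beta-silicon effect and loss of silicon restores the indole, while protonation of the dimethylamino group with exactly one equivalent of acid shields it from N-bromination and blocks retro-Mannich loss of the side chain without leaving free strong acid for protodesilylation.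

**Compound list**

1 | 3,4-dibromoaniline | Nc1ccc(Br)c(Br)c1 | starting material
2 | 4,5-dibromo-2-iodoaniline | Nc1cc(Br)c(Br)cc1I | intermediate
3 | N-(4,5-dibromo-2-iodophenyl)formamide | O=CNc1cc(Br)c(Br)cc1I | intermediate
4 | 4,5-dibromo-2-iodo-N-methylaniline | CNc1cc(Br)c(Br)cc1I | intermediate
5 | N,N-dimethylprop-2-yn-1-amine | CN(C)CC#C | starting material
6 | chlorotrimethylsilane | C[Si](C)(C)Cl | starting material
7 | lithium 3-(dimethylamino)prop-1-yn-1-ide | [Li]C#CCN(C)C | intermediate
8 | N,N-dimethyl-3-(trimethylsilyl)prop-2-yn-1-amine | CN(C)CC#C[Si](C)(C)C | intermediate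
9 | 5,6-dibromo-1-methyl-2-(trimethylsilyl)gramine | CN(C)Cc1c([Si](C)(C)C)n(C)c2cc(Br)c(Br)cc12 | intermediate
10 | 5,6-dibromo-1-methyl-2-(trimethylsilyl)gramine methanesulfonate | C[NH+](C)Cc1c([Si](C)(C)C)n(C)c2cc(Br)c(Br)cc12.CS(=O)(=O)[O-] | intermediate
11 | 2,5,6-tribromo-1-methylgramine methanesulfonate | C[NH+](C)Cc1c(Br)n(C)c2cc(Br)c(Br)cc12.CS(=O)(=O)[O-] | intermediate
12 | 2,5,6-tribromo-1-methylgramine | CN(C)Cc1c(Br)n(C)c2cc(Br)c(Br)cc12 | target

**Step count**

Total step count: 6. Longest linear sequence: 5 steps (steps 1, 2, 3, 5, 6); step 4 is the one-step side branch to the alkyne.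

**Steps most likely to fail**

Step 5 (annulation). What may go wrong is oxidative addition also at the C–Br bonds, leading to oligomers; base-induced loss of the alkynyl silicon before insertion, which removes the regiocontrol; or sequestration of palladium by the propargylic amine. The fallback sets out from compound 4 and comes back at compound 12, replacing steps 5 and 6. It builds the indole without the side chain and brings in the aminomethyl group by a Mannich reaction.
- Sonogashira coupling of 4 with ethynyltrimethylsilane (PdCl2(PPh3)2, CuI, Et3N, rt, where only the iodide should react) would give 4,5-dibromo-N-methyl-2-[(trimethylsilyl)ethynyl]aniline F1.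
- K2CO3 in MeOH would remove silicon to give 4,5-dibromo-2-ethynyl-N-methylaniline F2.
- CuI in DMF at 100 °C would close ring B by 5-endo-dig hydroamination to 5,6-dibromo-1-methyl-1H-indole F3.
- Dimethylmethylideneammonium iodide (Eschenmoser's salt) in MeCN would aminomethylate C3 to give 5,6-dibromo-1-methylgramine F4.
- MsOH would convert this into 5,6-dibromo-1-methylgramine methanesulfonate F5, which NBS should brominate at C2 (attack at C3, 1,2-shift of bromine, loss of the C2 proton, the usual course for 3-alkylindoles). This gives salt 11 and, after basic work-up, target 12.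

Step 6 (bromodesilylation). What may go wrong is oxidation of the dimethylamino group by the brominating agent where protonation is incomplete, ipso attack at C3 with expulsion of the aminomethyl side chain, or protodesilylation by the acid ahead of bromination. The fallback sets out from compound 4 and comes back at compound 12. It places bromine on C2 before any amine is present.
- Annulation of 4 with commercial 3-(trimethylsilyl)prop-2-yn-1-ol under the step 5 conditions would give [5,6-dibromo-1-methyl-2-(trimethylsilyl)-1H-indol-3-yl]methanol F6.
- NBS in CH2Cl2 at 0 °C would give (2,5,6-tribromo-1-methyl-1H-indol-3-yl)methanol F7.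
- MnO2 in CH2Cl2 would give 2,5,6-tribromo-1-methyl-1H-indole-3-carbaldehyde F8.
- Reductive amination with Me2NH and NaBH(OAc)3 in 1,2-dichloroethane at rt would give 12.

Step 1 (iodination). What may go wrong is iodination at the crowded ortho position between nitrogen and bromine, or a second iodination of the product. The fallback sets out from compound 1 and comes back at compound 2. It uses amide-directed C–H activation in place of free electrophilic substitution.
- Acetylation of 1 with Ac2O would give N-(3,4-dibromophenyl)acetamide F9.
- Ortho C–H iodination with catalytic Pd(OAc)2, TsOH and NIS, in which cyclopalladation by divalent palladium should take place at the ortho C–H not flanked by bromine, would give N-(4,5-dibromo-2-iodophenyl)acetamide F10.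
- HCl in EtOH at reflux would remove the acetyl group to give 2.

**Further compounds**

F1 | step 5 | 4,5-dibromo-N-methyl-2-[(trimethylsilyl)ethynyl]aniline | CNc1cc(Br)c(Br)cc1C#C[Si](C)(C)C
F2 | step 5 | 4,5-dibromo-2-ethynyl-N-methylaniline | CNc1cc(Br)c(Br)cc1C#C
F3 | step 5 | 5,6-dibromo-1-methyl-1H-indole | Cn1ccc2cc(Br)c(Br)cc21
F4 | step 5 | 5,6-dibromo-1-methylgramine | CN(C)Cc1cn(C)c2cc(Br)c(Br)cc12
F5 | step 5 | 5,6-dibromo-1-methylgramine methanesulfonate | C[NH+](C)Cc1cn(C)c2cc(Br)c(Br)cc12.CS(=O)(=O)[O-]
F6 | step 6 | [5,6-dibromo-1-methyl-2-(trimethylsilyl)-1H-indol-3-yl]methanol | OCc1c([Si](C)(C)C)n(C)c2cc(Br)c(Br)cc12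
F7 | step 6 | (2,5,6-tribromo-1-methyl-1H-indol-3-yl)methanol | OCc1c(Br)n(C)c2cc(Br)c(Br)cc12
F8 | step 6 | 2,5,6-tribromo-1-methyl-1H-indole-3-carbaldehyde | O=Cc1c(Br)n(C)c2cc(Br)c(Br)cc12
F9 | step 1 | N-(3,4-dibromophenyl)acetamide | CC(=O)Nc1ccc(Br)c(Br)c1
F10 | step 1 | N-(4,5-dibromo-2-iodophenyl)acetamide | CC(=O)Nc1cc(Br)c(Br)cc1I
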